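Product at 1.0 h is your question, with intermediate beside it; here is our quick number, then your forecast.

| setting | amber | violet | grey | flask |
|---|---|---|---|---|
| substrate | 0.060 M | 0.13 M | 0.089 M | 0.089 M |
| reagent | 0.089 M | 0.089 M | 0.089 M | 0.0890 M |
| scavenger | 0.0712 M | 0.0712 M | 0.036 M | 0.0712 M |
| remark | run made earlier | run made earlier | run made earlier |  |
| time |  |  |  | 1.0 h |

| run | time / min | product / % | intermediate / % |
|---|---|---|---|
| amber | 3.00 | 1.5 | 3.0 |
| amber | 5.00 | 3.3 | 7.8 |
| amber | 8.00 | 3.3 | 11.8 |
| amber | 12.0 | 7.1 | 13.0 |
| amber | 20.0 | 17.0 | 14.1 |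
| amber | 40.0 | 36.9 | 8.4 |
| violet | 6.00 | 0 | 8.8 |
| violet | 12.0 | 8.4 | 13.1 |
| violet | 20.0 | 17.0 | 11.9 |
| violet | 25.0 | 20.9 | 10.8 |
| violet | 30.0 | 24.0 | 10.1 |
| violet | 40.0 | 29.3 | 7.2 |
| grey | 3.00 | 1.3 | 5.5 |
| grey | 10.0 | 6.2 | 11.6 |
| grey | 15.0 | 11.2 | 15.4 |
| grey | 25.0 | 22.4 | 12.3 |
| grey | 40.0 | 32.0 | 8.8 |

(each reading ± 1 percentage point)



1. concentration of product at 1.0 h, in M
2. concentration of intermediate at 1.0 h, in M

We take product plus intermediate as the substrate that has taken up reagent, and call that share X. At 40.0 min X is 45.3% in the amber run and smaller, 36.5%, in the violet run, whose substrate charge is larger, so we let both partners count. The flask charges them equally, like the grey run, and that symmetric case is our zero: under a second-order law at equal charges c, the odds of uptake, X against the share not taken up, grow as k c t, with t the time. The last grey reading gives 0.194 M⁻¹ min⁻¹ for k, the uptake constant, an apparent second-order rate constant. It is a rough reading with its scatter. For the flask the odds are 1.03, so we commit to 0.0452 M of product and intermediate together.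

Your forecast gives 0.037 M of product and 0.0067 M of intermediate, 0.0437 M together, and we share its "Halving the scavenger has no clear effect".

The flask gives 0.0387 M of product and 0.00478 M of intermediate, 0.0435 M together.

    substrate + reagent ⇌ intermediate (K = 140 M⁻¹, k = 0.00430 M⁻¹ s⁻¹)
    intermediate ⇌ product + released group (K = 0.140 M, k = 0.00130 s⁻¹)
    substrate + released group ⇌ idle adduct, settled at all times (K = 1900 M⁻¹)
    scavenger + released group → scavenged by-product (k = 0.290 M⁻¹ s⁻¹)

The forecast's product stands within tolerance; its intermediate is 1.40 times the flask's. The flask's own uptake constant comes to 0.179 M⁻¹ min⁻¹. A neighbouring flask charged with 0.022 M of substrate has unequal partners, so our k from the grey run goes into the unequal-charge form of the law. There 2.18 is the growth of the ratio of reagent to substrate, and it gives 0.0134 M taken up. That neighbouring flask holds 0.0119 M of product and 0.00185 M of intermediate, 0.0138 M together.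

Readings and results come from a simulation with constants of no real substance.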